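3 questions stand before this flask is run again, and one decision hangs on them: charge the recipe as written, or add reagent for safety.

    substrate + target → side product (k1 = 0.48 L mol⁻¹ s⁻¹)
    reagent + catalyst + intermediate → catalyst + target (k2 = 440 L² mol⁻² s⁻¹)
    substrate + catalyst → catalyst + intermediate (k3 = 88 L mol⁻¹ s⁻¹)

substrate 0.050 M; reagent 1.20 equiv; catalyst 2 mol%; time 12 h

- a species is counted by the substrate in it: one side product counts as two
- the reaction counts as stopped when no species that holds the substrate changes by six tenths of a point or more over the second half of the time
- run time (flask): 12 h

1. which holds at 12 h: what has brought the reaction to rest, or that it has not come to rest (all of the substrate has reacted / it is still moving / the reagent has run out first / no working catalyst is left)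
2. share of the substrate used up at 12 h
3. target at 12 h, in percent of the substrate charged

Both catalysed steps hand the catalyst back, so it stays at 0.00100 M and the main road turns pseudo-first-order. Substrate goes to intermediate at a = 0.0880 s⁻¹, and intermediate goes to target at b = 0.0264 s⁻¹, with reagent held at its charge. In 12 h, a amounts to 3802 lifetimes, so conversion comes to 100%. Reagent stands above one equivalent, so this flask should end thus: all of the substrate has reacted.

The danger is the side step, which takes substrate and target together. Integrating substrate times target over the two exponentials, and counting one side product as two, gives a product of two factors. The first is a selectivity factor, s = 0.48 L mol⁻¹ s⁻¹ times 0.050 M over a = 0.273. The second is w = b/(a+b) = 0.231. Their base-ten logarithms, −0.564 and −0.637, add to −1.20, so L = 6.29%: the leak, the share of charged substrate lost to side product with reagent held at its charge. Target is then 93.7%. In L, added reagent raises w, while catalyst cancels from w and sits under s. So the recipe stays as written, with no reagent added.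

The forecast says all of the substrate has reacted, with conversion 100% and target 94%, by way of “Integrating the sequential profile gives”. L carries that integral as one product.

Simulated, this flask ends thus: all of the substrate has reacted, with conversion 100% and target 95.1%. At 12.0 h it holds side product 4.94% and 19% of its reagent, a reading of 0.785 of L. The neighbour charged with 4.80 equiv has b = 0.106 s⁻¹, so L there is 14.9% and target 85.1%. Computed, that neighbour holds target 88.5% and side product 11.5%, more side product than this flask.

Its constants stand for no real mixture; the result is computed.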